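## Retrosynthetic overview

1. The route rests on one feature: quaternary C8 is bonded to C9, the carbon β to the lactone carbonyl C20. Ring C (C8, C9, C11, C12, C13, C14) shares C9–C11–C12 with the 20→12 δ-lactone (a 2-oxabicyclo[3.3.1]nonane) and C8/C13/C14 with ring D (a bicyclo[3.2.1]octane). C8–C9 is therefore cut back to a ring D cyclopentene (tertiary C8 radical) and the C9=C10 enoate of a dihydropyranone hung on C13 through C12.
2. Precursor: ring D from an oxazolidinone syn-aldol (sets C13) and ring-closing metathesis; C12 by reagent-controlled allylboration; lactone by acryloylation and ring-closing metathesis.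
3. After ring C: α-methylenation of the lactone (C1), then C7 and a 2-silyloxydiene (C2–C5) are built on the C8 arm; one intramolecular Diels–Alder reaction forms C1–C2 and C5–C10 and closes rings B and A together.
4. Ring A end game: C19 (formyl), then C18 (methyl) at C4; C2=C3 alkene; one oxidation to the C7/C19 acids and the C16 ketone; β-face dihydroxylation; C16 methylenation.
5. Ring order: D, lactone, C, then B and A in one step.

Key step: step 11

Remark: ent-gibberellane atom numbers are used and β is the face of H5, C18 and C7; C16 goes through the key step as a triisopropylsilyl ether of the alcohol (cis to C12) and the ring D alkene is C8=C15, which gives the same tertiary C8 radical as a C8=C14 isomer; the natural C6 configuration (C7 trans to C4) is assumed to be the thermodynamically preferred one.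

## Route

Step 1
Reactants: 1 3-bromobut-3-en-1-ol
Product: 2 [(3-bromobut-3-en-1-yl)oxy](tert-butyl)dimethylsilane
Conditions: TBSCl, imidazole, CH2Cl2, rt
Reagents that add atoms: tert-butyldimethylsilyl chloride, CC(C)(C)[Si](C)(C)Cl
Why: Standard silyl ether protection of the primary alcohol; a silyl ether is chosen for the arm because it offers no weak C–H bond to the later C8 radical.

Step 2
Reactants: 2 [(3-bromobut-3-en-1-yl)oxy](tert-butyl)dimethylsilane; 3 (4R)-3-acryloyl-4-benzyl-1,3-oxazolidin-2-one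
Product: 5 (4R)-4-benzyl-3-{6-[(tert-butyldimethylsilyl)oxy]-4-methylidenehexanoyl}-1,3-oxazolidin-2-one, via Grignard reagent 4 (not isolated)
Conditions: Mg, THF, 45 °C; CuBr·SMe2 (20 mol %), THF/Me2S, −78 °C; 3, −78 to −30 °C; aq. NH4Cl
Reagents that add atoms: none
Why: Copper-catalysed conjugate addition of the alkenyl Grignard reagent to the N-acryloyl imide joins C8 (with its arm) to the C14–C13–C12 chain; no stereocentre is formed.

Step 3
Reactants: 5 (4R)-4-benzyl-3-{6-[(tert-butyldimethylsilyl)oxy]-4-methylidenehexanoyl}-1,3-oxazolidin-2-one; 6 acrolein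
Product: 7 (4R)-4-benzyl-3-[(2R,3S)-2-{4-[(tert-butyldimethylsilyl)oxy]-2-methylidenebutyl}-3-hydroxypent-4-enoyl]-1,3-oxazolidin-2-one
Conditions: Bu2BOTf, iPr2NEt, CH2Cl2, −78 to 0 °C; 6, −78 to 0 °C; pH 7 buffer, MeOH, H2O2, 0 °C
Reagents that add atoms: none
Why: Evans syn-aldol reaction: the (Z)-boron enolate reacts through a chair transition state on the face away from the benzyl group of the (R)-auxiliary, which should set C13 (R in 7) and the syn C16 carbinol (S in 7).

Step 4
Reactants: 7 the syn-aldol adduct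
Product: 8 (4R)-4-benzyl-3-{[(1R,2S)-4-{2-[(tert-butyldimethylsilyl)oxy]ethyl}-2-hydroxycyclopent-3-en-1-yl]carbonyl}-1,3-oxazolidin-2-one
Conditions: second-generation Grubbs catalyst (3 mol %), CH2Cl2, 40 °C
Reagents that add atoms: none
Why: Ring-closing metathesis between the vinyl group of the allylic alcohol and the 1,1-disubstituted alkene closes ring D as the C15=C8 cyclopentene; these are the only two alkenes, so no other ring can form.

Step 5
Reactants: 8 the ring D cyclopentenol imide
Product: 9 (4R)-4-benzyl-3-{[(1R,2S)-4-{2-[(tert-butyldimethylsilyl)oxy]ethyl}-2-[(triisopropylsilyl)oxy]cyclopent-3-en-1-yl]carbonyl}-1,3-oxazolidin-2-one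
Conditions: TIPSOTf, 2,6-lutidine, CH2Cl2, −40 to 0 °C
Reagents that add atoms: triisopropylsilyl trifluoromethanesulfonate, CC(C)[Si](OS(=O)(=O)C(F)(F)F)(C(C)C)C(C)C
Why: Silylation of the C16 alcohol with the silyl triflate; the hindered secondary triisopropylsilyl ether should outlast the primary tert-butyldimethylsilyl ether of the arm.

Step 6
Reactants: 9 the bis-silylated imide
Product: 10 [(1S,2S)-4-{2-[(tert-butyldimethylsilyl)oxy]ethyl}-2-[(triisopropylsilyl)oxy]cyclopent-3-en-1-yl]methanol
Conditions: LiBH4, MeOH (1 equiv), THF, 0 °C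
Reagents that add atoms: none
Why: Reductive cleavage of the N-acyl oxazolidinone gives the primary alcohol at C12 and returns the auxiliary; C13 is not epimerised.

Step 7
Reactants: 10 the primary alcohol
Product: 11 (1R,2S)-4-{2-[(tert-butyldimethylsilyl)oxy]ethyl}-2-[(triisopropylsilyl)oxy]cyclopent-3-ene-1-carbaldehyde
Conditions: Dess–Martin periodinane, NaHCO3, CH2Cl2, rt
Reagents that add atoms: none
Why: Dess–Martin oxidation under buffered conditions gives the β-silyloxy aldehyde without epimerisation at C13 or β-elimination.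

Step 8
Reactants: 11 the aldehyde
Product: 12 (1S)-1-[(1S,2S)-4-{2-[(tert-butyldimethylsilyl)oxy]ethyl}-2-[(triisopropylsilyl)oxy]cyclopent-3-en-1-yl]but-3-en-1-ol
Conditions: (−)-Ipc2BOMe, allylMgBr, Et2O, −78 °C to rt; 11, −78 °C; NaOH, H2O2, 0 °C to rt
Reagents that add atoms: (−)-B-allyldiisopinocampheylborane, C=CCB([C@@H]1C[C@@H]2C[C@H]([C@H]1C)C2(C)C)[C@@H]1C[C@@H]2C[C@H]([C@H]1C)C2(C)C
Why: Brown allylboration through a chair transition state: the isopinocampheyl groups derived from (+)-α-pinene should direct the allyl group to the Si face of the aldehyde and give the (S)-carbinol at C12 under reagent control.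

Step 9
Reactants: 12 the homoallylic alcohol; 13 acryloyl chloride
Product: 14 (1S)-1-[(1S,2S)-4-{2-[(tert-butyldimethylsilyl)oxy]ethyl}-2-[(triisopropylsilyl)oxy]cyclopent-3-en-1-yl]but-3-en-1-yl prop-2-enoate
Conditions: iPr2NEt, DMAP (cat.), CH2Cl2, 0 °C
Reagents that add atoms: none
Why: Acylation of the secondary alcohol gives the acrylate needed for lactone closure; no stereocentre is touched.

Step 10
Reactants: 14 the acrylate
Product: 15 (6S)-6-[(1S,2S)-4-{2-[(tert-butyldimethylsilyl)oxy]ethyl}-2-[(triisopropylsilyl)oxy]cyclopent-3-en-1-yl]-5,6-dihydro-2H-pyran-2-one (key-step precursor)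
Conditions: second-generation Grubbs catalyst (5 mol %), CH2Cl2, 40 °C
Reagents that add atoms: none
Why: Ring-closing metathesis of the acrylate with the allyl group forms the dihydropyranone (C9=C10); the trisubstituted ring D alkene is too hindered to take part.

Step 11
Reactants: 15 the ring D cyclopentene bearing the C12 dihydropyranone on C13
Product: 16 tricyclic lactone (ring C, ring D and the 20→12 δ-lactone; C8 bears CH2CH2OTBS, C16 bears OTIPS, C10 is CH2; C8, C9, C12, C13 as in the target)
Conditions: Fe(acac)3 (0.5 equiv), PhSiH3 (2.5 equiv), EtOH/ethylene glycol (5:1), 0.02 M, 60 °C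
Reagents that add atoms: none
Why: Fe(acac)3 and PhSiH3 generate an iron hydride that transfers a hydrogen atom to C15 of the trisubstituted C8=C15 alkene (Markovnikov), and the resulting tertiary C8 radical adds to C9, the β-carbon of the lactone enoate, after which the C10 radical is reduced to the enolate and protonated by ethanol. The closest known reaction type is the iron-hydride hydrogen-atom-transfer reductive coupling of an unactivated alkene with an α,β-unsaturated ester or lactone (a Giese-type addition), run here intramolecularly. One ring is closed, ring C (C8, C9, C11, C12, C13, C14), by 6-exo-trig attack, and this closure also completes the bicyclo[3.2.1]octane with ring D and the 2-oxabicyclo[3.3.1]nonane with the lactone. Both new stereocentres are fixed by geometry: the C9–C11–C12 link can bridge C13 and C8 only on the ring D face that carries C12, which sets C8, and C8 can reach C9 only on the lactone face cis to C13 (through the half-chair with C13 axial at C12), which sets C9. The step needs hydrogen-atom transfer to the ring D alkene and not to the enoate, which the preference of the iron hydride for the more substituted, electron-rich alkene should secure, and the alkyl radical then meets an electron-poor alkene of suitable polarity. The silyl ethers offer no weak C–H bond within reach of C8, and high dilution suppresses intermolecular coupling.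

Step 12
Reactants: 16 the tricyclic lactone
Product: 17 10-(dimethylaminomethyl) lactone (C1 on C10, anti to C8)
Conditions: LiN(iPr)2, THF, −78 °C; Me2N=CH2 I, −78 °C to rt
Reagents that add atoms: N,N-dimethylmethyleneiminium iodide, C=[N+](C)C.[I-]
Why: Mannich reaction of the lactone lithium enolate (first half of an Eschenmoser methylenation) adds C1 at C10 on the face away from the axial C8; the new C10 centre is removed in step 13.

Step 13
Reactants: 17 the Mannich base
Product: 19 α-methylene lactone (C10=C1), via ammonium iodide 18 (not isolated)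
Conditions: MeI, CH2Cl2, rt; then aq. NaHCO3, CH2Cl2, rt
Reagents that add atoms: none
Why: N-Methylation and base-induced β-elimination of trimethylamine (second half of the Eschenmoser methylenation) give the dienophile C10=C1.

Step 14
Reactants: 19 the α-methylene lactone
Product: 20 primary alcohol (C5–OH on the C8 arm)
Conditions: HF·pyridine, pyridine, THF, 0 °C
Reagents that add atoms: none
Why: Fluoride-mediated desilylation cleaves the unhindered primary tert-butyldimethylsilyl ether much faster than the hindered secondary triisopropylsilyl ether.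

Step 15
Reactants: 20 the primary alcohol
Product: 21 aldehyde (C5 aldehyde, C6 methylene on quaternary C8)
Conditions: Dess–Martin periodinane, NaHCO3, CH2Cl2, rt
Reagents that add atoms: none
Why: Dess–Martin oxidation of the primary alcohol; the α-methylene lactone and the silyl ether are inert.

Step 16
Reactants: 21 the aldehyde
Product: 23 (E)-enone (C6 bears CH2OH = C7; C5=C4–C3(=O)–C2H3), via hydroxymethyl aldehyde 22 (not isolated)
Conditions: aq. HCHO (3 equiv), (R)-2-[diphenyl(trimethylsilyloxy)methyl]pyrrolidine (20 mol %), pH 7 phosphate buffer, toluene, rt; aqueous wash; Ph3P=CHC(O)CH3, toluene, 40 °C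
Reagents that add atoms: formaldehyde, C=O; 1-(triphenylphosphoranylidene)propan-2-one, CC(=O)C=P(c1ccccc1)(c1ccccc1)c1ccccc1
Why: Enamine-catalysed α-hydroxymethylation of the aldehyde (organocatalytic cross-aldol with formaldehyde) followed by Wittig olefination: the diphenyl(silyloxy)methyl group shields one face of the (E)-enamine, so formaldehyde should add from the other face and set C6 (S in 22), the aldol is trapped before it can dehydrate or epimerise, and the stabilised ylide gives the (E)-enone.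

Step 17
Reactants: 23 the hydroxy enone
Product: 24 2-silyloxydiene (C2=C3(OTBS)–C4=C5, C7–OTBS)
Conditions: TBSOTf (2.5 equiv), Et3N, CH2Cl2, −78 to 0 °C
Reagents that add atoms: tert-butyldimethylsilyl trifluoromethanesulfonate, CC(C)(C)[Si](C)(C)OS(=O)(=O)C(F)(F)F
Why: The silyl triflate and amine silylate the C7 alcohol and convert the methyl ketone, by enolisation at the methyl group, into the 2-silyloxy-1,3-diene with the (E)-C4=C5 geometry kept.

Step 18
Reactants: 24 the silyloxydiene with the α-methylene lactone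
Product: 25 pentacyclic silyl enol ether (rings A to D and lactone; C3(OTBS)=C4; A/B trans, 5β-H)
Conditions: toluene (0.01 M), 2,6-di-tert-butyl-4-methylphenol (cat.), 130 °C, sealed tube
Reagents that add atoms: none
Why: Thermal intramolecular Diels–Alder reaction closes ring B (C10–C5) and ring A (C1–C2) at once: the C6–C8–C9 tether delivers C5 to the C10 face cis to C8 (fixing C10), and the transition state with the lactone carbonyl C20 endo and the tether exo, which keeps the diene clear of quaternary C8, should give the trans A/B fusion (H5 anti to C20).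

Step 19
Reactants: 25 the pentacyclic silyl enol ether
Product: 27 4-(hydroxymethylidene)-3-ketone (C19 on C4), via keto acetal 26 (not isolated)
Conditions: HC(OMe)3, Me3SiOTf (10 mol %), CH2Cl2, −78 °C; then 10% aq. oxalic acid on silica gel, CH2Cl2, rt
Reagents that add atoms: trimethyl orthoformate, COC(OC)OC; water, O
Why: Mukaiyama-type addition of the regiodefined C3–C4 silyl enol ether to the dimethoxycarbenium ion places C19 on C4 only, and mild hydrolysis of the β-keto acetal gives the hydroxymethylene ketone, in which C4 is planar.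

Step 20
Reactants: 27 the hydroxymethylene ketone
Product: 28 4β-methyl-4α-formyl-3-ketone (C4 quaternary)
Conditions: MeI, K2CO3, acetone, rt
Reagents that add atoms: iodomethane, CI
Why: C-Methylation of the potassium enolate of the formyl ketone: MeI should enter on the β face, anti to the axial C20 lactone carbonyl on C10, so that C18 is β and the C19 formyl group α (axial).

Step 21
Reactants: 28 the formyl methyl ketone
Product: 29 C2=C3 enol triflate (3-OTf)
Conditions: KN(SiMe3)2, THF, −78 °C; PhNTf2, −78 to 0 °C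
Reagents that add atoms: N-phenylbis(trifluoromethanesulfonimide), O=S(=O)(N(c1ccccc1)S(=O)(=O)C(F)(F)F)C(F)(F)F
Why: The ketone can enolise only toward C2 because C4 is quaternary, and O-triflation of the potassium enolate gives the enol triflate.

Step 22
Reactants: 29 the enol triflate
Product: 30 C2=C3 alkene (19-aldehyde, 7-OTBS, 16-OTIPS)
Conditions: Pd(OAc)2 (5 mol %), PPh3 (10 mol %), Bu3N, HCO2H, DMF, 60 °C
Reagents that add atoms: none
Why: Palladium-catalysed formate reduction of the enol triflate (oxidative addition, hydride transfer from formate, reductive elimination) gives the alkene without touching the aldehyde or the lactone.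

Step 23
Reactants: 30 the bis-silyl ether
Product: 31 7,16-diol 19-aldehyde
Conditions: 48% aq. HF, MeCN, rt to 40 °C
Reagents that add atoms: none
Why: Acidic fluoride removes both silyl ethers; the non-enolisable C19 aldehyde, the alkene and the lactone are stable to it.

Step 24
Reactants: 31 the diol aldehyde
Product: 32 16-oxo-7,19-dioic acid (C2=C3 alkene, lactone intact)
Conditions: CrO3, H2SO4, H2O, acetone, 0 °C
Reagents that add atoms: water, O
Why: Jones oxidation converts the C7 primary alcohol and the C19 aldehyde to the acids and the C16 alcohol to the ketone in one operation; the isolated alkene and the lactone are inert, and the transient C7 aldehyde can only relax toward the more stable natural C6 configuration.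

Step 25
Reactants: 32 the keto diacid
Product: 33 2β,3β-dihydroxy-16-oxo-7,19-dioic acid
Conditions: OsO4 (2 mol %), N-methylmorpholine N-oxide, acetone/H2O, rt
Reagents that add atoms: N-methylmorpholine N-oxide, C[N+]1([O-])CCOCC1; water, O
Why: Catalytic OsO4 syn-dihydroxylation of the C2=C3 alkene should occur on the β face, because the α face is screened by the axial C19 carboxyl on C4 and the C20 lactone carbonyl on C10, giving the cis-2β,3β-diol.

Step 26
Reactants: 33 the 16-ketone
Product: 34 CNP0212122.1 (target)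
Conditions: Ph3PCH3Br, KOtBu (8 equiv each), THF, rt to 50 °C; aq. citric acid
Reagents that add atoms: methylidenetriphenylphosphorane, C=P(c1ccccc1)(c1ccccc1)c1ccccc1
Why: Wittig methylenation of the C16 ketone with excess ylide, which first deprotonates the acids and alcohols; the carboxylates and the lactone do not react and the bridgehead C13 cannot epimerise.

## Compound list

1 | 3-bromobut-3-en-1-ol | C=C(Br)CCO | starting material
2 | [(3-bromobut-3-en-1-yl)oxy](tert-butyl)dimethylsilane | C=C(Br)CCO[Si](C)(C)C(C)(C)C | intermediate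
3 | (4R)-3-acryloyl-4-benzyl-1,3-oxazolidin-2-one | C=CC(=O)N1[C@H](Cc2ccccc2)COC1=O | starting material
4 | {4-[(tert-butyldimethylsilyl)oxy]but-1-en-2-yl}magnesium bromide | C=C([Mg]Br)CCO[Si](C)(C)C(C)(C)C | intermediate
5 | (4R)-4-benzyl-3-{6-[(tert-butyldimethylsilyl)oxy]-4-methylidenehexanoyl}-1,3-oxazolidin-2-one | C=C(CCO[Si](C)(C)C(C)(C)C)CCC(=O)N1[C@H](Cc2ccccc2)COC1=O | intermediate
6 | acrolein | C=CC=O | starting material
7 | (4R)-4-benzyl-3-[(2R,3S)-2-{4-[(tert-butyldimethylsilyl)oxy]-2-methylidenebutyl}-3-hydroxypent-4-enoyl]-1,3-oxazolidin-2-one | C=C[C@H](O)[C@@H](CC(=C)CCO[Si](C)(C)C(C)(C)C)C(=O)N1[C@H](Cc2ccccc2)COC1=O | intermediate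
8 | (4R)-4-benzyl-3-{[(1R,2S)-4-{2-[(tert-butyldimethylsilyl)oxy]ethyl}-2-hydroxycyclopent-3-en-1-yl]carbonyl}-1,3-oxazolidin-2-one | O[C@H]1C=C(CCO[Si](C)(C)C(C)(C)C)C[C@H]1C(=O)N1[C@H](Cc2ccccc2)COC1=O | intermediate
9 | (4R)-4-benzyl-3-{[(1R,2S)-4-{2-[(tert-butyldimethylsilyl)oxy]ethyl}-2-[(triisopropylsilyl)oxy]cyclopent-3-en-1-yl]carbonyl}-1,3-oxazolidin-2-one | CC(C)[Si](C(C)C)(C(C)C)O[C@H]1C=C(CCO[Si](C)(C)C(C)(C)C)C[C@H]1C(=O)N1[C@H](Cc2ccccc2)COC1=O | intermediate
10 | [(1S,2S)-4-{2-[(tert-butyldimethylsilyl)oxy]ethyl}-2-[(triisopropylsilyl)oxy]cyclopent-3-en-1-yl]methanol | CC(C)[Si](C(C)C)(C(C)C)O[C@H]1C=C(CCO[Si](C)(C)C(C)(C)C)C[C@H]1CO | intermediate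
11 | (1R,2S)-4-{2-[(tert-butyldimethylsilyl)oxy]ethyl}-2-[(triisopropylsilyl)oxy]cyclopent-3-ene-1-carbaldehyde | CC(C)[Si](C(C)C)(C(C)C)O[C@H]1C=C(CCO[Si](C)(C)C(C)(C)C)C[C@H]1C=O | intermediate
12 | (1S)-1-[(1S,2S)-4-{2-[(tert-butyldimethylsilyl)oxy]ethyl}-2-[(triisopropylsilyl)oxy]cyclopent-3-en-1-yl]but-3-en-1-ol | CC(C)[Si](C(C)C)(C(C)C)O[C@H]1C=C(CCO[Si](C)(C)C(C)(C)C)C[C@H]1[C@@H](O)CC=C | intermediate
13 | acryloyl chloride | C=CC(=O)Cl | starting material
14 | (1S)-1-[(1S,2S)-4-{2-[(tert-butyldimethylsilyl)oxy]ethyl}-2-[(triisopropylsilyl)oxy]cyclopent-3-en-1-yl]but-3-en-1-yl prop-2-enoate | CC(C)[Si](C(C)C)(C(C)C)O[C@H]1C=C(CCO[Si](C)(C)C(C)(C)C)C[C@H]1[C@@H](OC(=O)C=C)CC=C | intermediate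
15 | (6S)-6-[(1S,2S)-4-{2-[(tert-butyldimethylsilyl)oxy]ethyl}-2-[(triisopropylsilyl)oxy]cyclopent-3-en-1-yl]-5,6-dihydro-2H-pyran-2-one (key-step precursor) | CC(C)[Si](C(C)C)(C(C)C)O[C@H]1C=C(CCO[Si](C)(C)C(C)(C)C)C[C@H]1[C@@H]1CC=CC(=O)O1 | intermediate
16 | tricyclic lactone (ring C, ring D, 20→12 δ-lactone; 8-CH2CH2OTBS, 16-OTIPS; key-step product) | CC(C)(C)[Si](C)(C)OCC[C@@]12C[C@H](O[Si](C(C)C)(C(C)C)C(C)C)[C@@H](C1)[C@@H]3C[C@H]2CC(=O)O3 | intermediate
17 | 10-(dimethylaminomethyl) derivative of 16 | CC(C)(C)[Si](C)(C)OCC[C@@]12C[C@H](O[Si](C(C)C)(C(C)C)C(C)C)[C@@H](C1)[C@@H]3C[C@H]2[C@@H](CN(C)C)C(=O)O3 | intermediate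
18 | trimethylammonium iodide of 17 | CC(C)(C)[Si](C)(C)OCC[C@@]12C[C@H](O[Si](C(C)C)(C(C)C)C(C)C)[C@@H](C1)[C@@H]3C[C@H]2[C@@H](C[N+](C)(C)C)C(=O)O3.[I-] | intermediate
19 | α-methylene lactone (C10=C1) | CC(C)(C)[Si](C)(C)OCC[C@@]12C[C@H](O[Si](C(C)C)(C(C)C)C(C)C)[C@@H](C1)[C@@H]3C[C@H]2C(=C)C(=O)O3 | intermediate
20 | primary alcohol (C5–OH) of 19 | OCC[C@@]12C[C@H](O[Si](C(C)C)(C(C)C)C(C)C)[C@@H](C1)[C@@H]3C[C@H]2C(=C)C(=O)O3 | intermediate
21 | C5 aldehyde | O=CC[C@@]12C[C@H](O[Si](C(C)C)(C(C)C)C(C)C)[C@@H](C1)[C@@H]3C[C@H]2C(=C)C(=O)O3 | intermediate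
22 | (6S)-6-(hydroxymethyl) C5 aldehyde | O=C[C@H](CO)[C@@]12C[C@H](O[Si](C(C)C)(C(C)C)C(C)C)[C@@H](C1)[C@@H]3C[C@H]2C(=C)C(=O)O3 | intermediate
23 | (E)-enone with C7 hydroxymethyl on C6 | CC(=O)/C=C/[C@H](CO)[C@@]12C[C@H](O[Si](C(C)C)(C(C)C)C(C)C)[C@@H](C1)[C@@H]3C[C@H]2C(=C)C(=O)O3 | intermediate
24 | (E)-2-silyloxydiene, C7–OTBS | C=C(O[Si](C)(C)C(C)(C)C)/C=C/[C@H](CO[Si](C)(C)C(C)(C)C)[C@@]12C[C@H](O[Si](C(C)C)(C(C)C)C(C)C)[C@@H](C1)[C@@H]3C[C@H]2C(=C)C(=O)O3 | intermediate
25 | pentacyclic C3(OTBS)=C4 silyl enol ether (A/B trans, 5β-H) | CC(C)[Si](C(C)C)(C(C)C)O[C@H]1C[C@]23C[C@H]1[C@@H]1C[C@H]2[C@@]2(CCC(O[Si](C)(C)C(C)(C)C)=C[C@H]2[C@@H]3CO[Si](C)(C)C(C)(C)C)C(=O)O1 | intermediate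
26 | 4-(dimethoxymethyl)-3-ketone (C4 epimers, configuration not relevant) | CC(C)[Si](C(C)C)(C(C)C)O[C@H]1C[C@]23C[C@H]1[C@@H]1C[C@H]2[C@@]2(CCC(=O)C(C(OC)OC)[C@H]2[C@@H]3CO[Si](C)(C)C(C)(C)C)C(=O)O1 | intermediate
27 | 4-(hydroxymethylidene)-3-ketone | CC(C)[Si](C(C)C)(C(C)C)O[C@H]1C[C@]23C[C@H]1[C@@H]1C[C@H]2[C@@]2(CCC(=O)/C(=C\O)[C@H]2[C@@H]3CO[Si](C)(C)C(C)(C)C)C(=O)O1 | intermediate
28 | 4β-methyl-4α-formyl-3-ketone | CC(C)[Si](C(C)C)(C(C)C)O[C@H]1C[C@]23C[C@H]1[C@@H]1C[C@H]2[C@@]2(CCC(=O)[C@@](C)(C=O)[C@H]2[C@@H]3CO[Si](C)(C)C(C)(C)C)C(=O)O1 | intermediate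
29 | C2=C3 enol triflate (3-OTf) | CC(C)[Si](C(C)C)(C(C)C)O[C@H]1C[C@]23C[C@H]1[C@@H]1C[C@H]2[C@@]2(CC=C(OS(=O)(=O)C(F)(F)F)[C@@](C)(C=O)[C@H]2[C@@H]3CO[Si](C)(C)C(C)(C)C)C(=O)O1 | intermediate
30 | C2=C3 alkene, 19-aldehyde, 7-OTBS, 16-OTIPS | CC(C)[Si](C(C)C)(C(C)C)O[C@H]1C[C@]23C[C@H]1[C@@H]1C[C@H]2[C@@]2(CC=C[C@@](C)(C=O)[C@H]2[C@@H]3CO[Si](C)(C)C(C)(C)C)C(=O)O1 | intermediate
31 | 7,16-diol 19-aldehyde | O[C@H]1C[C@]23C[C@H]1[C@@H]1C[C@H]2[C@@]2(CC=C[C@@](C)(C=O)[C@H]2[C@@H]3CO)C(=O)O1 | intermediate
32 | 16-oxo-7,19-dioic acid (C2=C3 alkene) | O=C1C[C@]23C[C@H]1[C@@H]1C[C@H]2[C@@]2(CC=C[C@@](C)(C(=O)O)[C@H]2[C@@H]3C(=O)O)C(=O)O1 | intermediate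
33 | 2β,3β-dihydroxy-16-oxo-7,19-dioic acid | O=C1C[C@]23C[C@H]1[C@@H]1C[C@H]2[C@@]2(C[C@H](O)[C@H](O)[C@@](C)(C(=O)O)[C@H]2[C@@H]3C(=O)O)C(=O)O1 | intermediate
34 | CNP0212122.1: 2β,3β-dihydroxy C20-gibberellin 7,19-dioic acid, C20 lactonised onto O12, 16-ene | C=C1C[C@]23C[C@H]1[C@@H]1C[C@H]2[C@@]2(C[C@H](O)[C@H](O)[C@@](C)(C(=O)O)[C@H]2[C@@H]3C(=O)O)C(=O)O1 | target

## Step count and risks

Total step count: 26. Longest linear sequence: 26 steps (1 to 34; the route is fully linear).

Steps most likely to fail, with fallbacks: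

Step 11. The 6-exo closure may be slow, because the lactone must first adopt the conformer with C13 axial; the C8 radical can then be reduced by a second hydrogen-atom transfer (net hydrogenation of the alkene), or the iron hydride can reduce the enoate. The fallback releases the same C8 radical without a metal hydride. It sets out from 15: oxymercuration–demercuration (Hg(OAc)2, THF/H2O; NaBH4, aq. NaOH, 0 °C) gives the tertiary C8 alcohol F1. Acylation with N-phthalimidoyl chlorooxoacetate (Et3N, DMAP, CH2Cl2) gives the tert-alkyl N-phthalimidoyl oxalate F2. Visible-light photoredox fragmentation (Ru(bpy)3(PF6)2, Hantzsch ester, iPr2NEt·HBF4, CH2Cl2/THF, blue light) forms the C8 radical with loss of CO2; 6-exo Giese closure and reduction come back at 16.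

Step 18. Endo/exo selection in the cycloaddition may be poor, giving the cis A/B fusion (wrong C5) beside the trans one. The fallback sets C5 by conjugate reduction instead of by the cycloaddition. It sets out from 25 (as the C5 epimer mixture): Saegusa–Ito dehydrogenation (Pd(OAc)2, MeCN, rt) gives the C4=C5 enone F3, which erases C5. Copper-hydride conjugate hydrosilylation (CuCl, NaOtBu, PPh3, Et3SiH, toluene) should deliver hydride to C5 on the β face, anti to the axial C20 carbonyl, and gives the triethylsilyl enol ether F4 with the trans fusion. F4 takes the place of 25 in step 19 and the route is rejoined at 27.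

Step 16. Enamine formation at the neopentyl aldehyde may be slow, the aldol may dehydrate to the 2-substituted acrolein, and facial control at C6 may erode. The fallback gives up kinetic control at C6 and sets it thermodynamically. It sets out from 21: silylation (TBSOTf, Et3N, CH2Cl2) gives the silyl enol ether F5. A Mukaiyama aldol reaction with aqueous formaldehyde (Yb(OTf)3, THF/H2O), followed by the Wittig reaction of step 16, comes back at 23 as a pair of C6 epimers, which is carried through steps 17 to 23. Dess–Martin oxidation of 31 then gives the keto dialdehyde F6, whose C6 is equilibrated with DBU (CH2Cl2, rt) to the natural configuration, and Pinnick oxidation (NaClO2, NaH2PO4, 2-methylbut-2-ene, t-BuOH/H2O) comes back at 32.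

## Further compounds

F1 | step 11 | tertiary C8 alcohol from hydration of 15 (C8 epimers) | CC(C)(C)[Si](C)(C)OCCC1(O)C[C@H](O[Si](C(C)C)(C(C)C)C(C)C)[C@@H](C1)[C@@H]4CC=CC(=O)O4
F2 | step 11 | tert-alkyl N-phthalimidoyl oxalate of F1 | CC(C)(C)[Si](C)(C)OCCC1(OC(=O)C(=O)ON2C(=O)c3ccccc3C2=O)C[C@H](O[Si](C(C)C)(C(C)C)C(C)C)[C@@H](C1)[C@@H]4CC=CC(=O)O4
F3 | step 18 | C4=C5 enone (3-ketone) from 25 | CC(C)[Si](C(C)C)(C(C)C)O[C@H]1C[C@]23C[C@H]1[C@@H]1C[C@H]2[C@@]2(CCC(=O)C=C2[C@@H]3CO[Si](C)(C)C(C)(C)C)C(=O)O1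
F4 | step 18 | C3(OSiEt3)=C4 triethylsilyl enol ether, 5β-H | CC(C)[Si](C(C)C)(C(C)C)O[C@H]1C[C@]23C[C@H]1[C@@H]1C[C@H]2[C@@]2(CCC(O[Si](CC)(CC)CC)=C[C@H]2[C@@H]3CO[Si](C)(C)C(C)(C)C)C(=O)O1
F5 | step 16 | tert-butyldimethylsilyl enol ether of aldehyde 21 (E/Z mixture) | CC(C)(C)[Si](C)(C)OC=C[C@@]12C[C@H](O[Si](C(C)C)(C(C)C)C(C)C)[C@@H](C1)[C@@H]3C[C@H]2C(=C)C(=O)O3
F6 | step 16 | 16-oxo-7,19-dialdehyde (C2=C3 alkene, natural C6) | O=C1C[C@]23C[C@H]1[C@@H]1C[C@H]2[C@@]2(CC=C[C@@](C)(C=O)[C@H]2[C@@H]3C=O)C(=O)O1
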